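The six-membered ring of the 7-oxabicyclo[4.1.0]heptan-2-one carries its methyl-bearing carbon C1 and its side-chain-bearing carbon C4 in a 1,4 relationship, and the exocyclic C(=CH2) carbon on C4 is a latent acetyl carbon. The ring is therefore assembled from isoprene and but-3-en-2-one: one catalytic, enantioselective, para-selective Diels–Alder reaction forms C5–C6 and C3–C4 and sets C4. Every ring oxygen (C2 ketone, C3 ester, C1–C6 epoxide) is then introduced under stereochemical relay from C4, while the acetyl group travels as an enol triflate and is turned into the cross-conjugated hydroxy dienone last, by carbonylative Stille coupling.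

Key step: step 1

Remark on numbering: ring positions are given throughout in the numbering of the final bicycle (C1 C–CH3, C2 C=O, C3 C–O ester, C4 C–side chain, C5 CH2, C6 epoxide CH).

Assumption: the facial sense of the oxazaborolidinium catalyst toward but-3-en-2-one is taken to parallel its behaviour with acrylate esters, so the catalyst built from (S)-α,α-diphenylprolinol is specified; if the enone binds in the opposite sense, the (R)-catalyst is used with no other change.

Step 1
Reactants: 1 isoprene; 2 methyl vinyl ketone (but-3-en-2-one)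
Product: 3 (R)-1-(4-methylcyclohex-3-en-1-yl)ethan-1-one
Conditions: (S)-B-(o-tolyl)oxazaborolidine from α,α-diphenylprolinol, protonated with HN(SO2CF3)2 (10 mol%), CH2Cl2, −78 to −40 °C
Reagents that add atoms: none
Why: Coordination of the enone carbonyl to the cationic boron lowers its LUMO, and a concerted, asynchronous [4+2] cycloaddition with s-cis isoprene forms C5–C6 (isoprene C1 to the enone β-carbon) and C3–C4 (isoprene C4 to the enone α-carbon) at once. The closest known reaction type is the Diels–Alder reaction of simple enones with 2-substituted butadienes under chiral oxazaborolidinium catalysis. The cyclohexene ring closes by intermolecular suprafacial [4+2] addition, both new σ-bonds being made in the same transition state. The single new stereocentre C4 is set by the catalyst, whose aryl group shields one face of the boron-bound enone so that the diene adds to the open face. The step needs para regioselectivity, secured by the larger HOMO coefficient at the isoprene CH2 next to the methyl-bearing carbon pairing with the enone β-carbon and sharpened by Lewis-acid activation, and it needs enantiofacial control, secured by the catalyst; no endo/exo question arises because only one stereocentre forms.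

Step 2
Reactants: 3 (R)-1-(4-methylcyclohex-3-en-1-yl)ethan-1-one
Product: 5 1-[(1R)-4-methylcyclohex-3-en-1-yl]ethenyl trifluoromethanesulfonate, via potassium enolate 4 (not isolated)
Conditions: KN(SiMe3)2, THF, −78 °C; then PhNTf2, −78 to 0 °C
Reagents that add atoms: N-phenylbis(trifluoromethanesulfonimide), O=S(=O)(N(c1ccccc1)S(=O)(=O)C(F)(F)F)C(F)(F)F
Why: Kinetic deprotonation of the methyl ketone at the unhindered CH3 (not at the ring methine C4) and O-sulfonylation of the terminal enolate is standard enol triflate formation; the C4 stereocentre is not touched, and the base-sensitive acetyl group is replaced by a robust handle.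

Step 3
Reactants: 5 1-[(1R)-4-methylcyclohex-3-en-1-yl]ethenyl trifluoromethanesulfonate
Product: 6 (5R)-2-hydroxy-2-methyl-5-[1-(trifluoromethanesulfonyloxy)ethenyl]cyclohexan-1-one (both epimers at the carbinol carbon)
Conditions: RuCl3·xH2O (1 mol%), 2KHSO5·KHSO4·K2SO4, NaHCO3, EtOAc/MeCN/H2O, rt, short reaction time
Reagents that add atoms: potassium peroxymonosulfate, [K+].[O-]S(=O)(=O)OO
Why: Catalytic ruthenium tetroxide ketohydroxylation: RuO4 should add to the electron-rich trisubstituted C1=C2 alkene in preference to the deactivated sulfonyloxy alkene, and further oxidation of the ruthenate ester gives the α-ketol with the ketone necessarily on the former CH carbon C2; the C1 carbinol centre forms unselectively and is removed in step 4.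

Step 4
Reactants: 6 (5R)-2-hydroxy-2-methyl-5-[1-(trifluoromethanesulfonyloxy)ethenyl]cyclohexan-1-one
Product: 8 (5R)-2-methyl-5-[1-(trifluoromethanesulfonyloxy)ethenyl]cyclohex-2-en-1-one, via chlorosulfite ester 7 (not isolated)
Conditions: SOCl2, pyridine, CH2Cl2, −10 °C to rt
Reagents that add atoms: none
Why: Dehydration of the tertiary alcohol through its chlorosulfite by pyridine-induced anti elimination toward C6–H should give the conjugated endocyclic C1=C6 enone, the thermodynamically favoured regioisomer, from both epimers of 6.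

Step 5
Reactants: 8 (5R)-2-methyl-5-[1-(trifluoromethanesulfonyloxy)ethenyl]cyclohex-2-en-1-one; 9 tiglic acid ((E)-2-methylbut-2-enoic acid)
Product: 10 (1S,6R)-3-methyl-2-oxo-6-[1-(trifluoromethanesulfonyloxy)ethenyl]cyclohex-3-en-1-yl (2E)-2-methylbut-2-enoate (ester trans to the alkenyl group)
Conditions: Mn(OAc)3·2H2O (excess), 9 (large excess), benzene, reflux with azeotropic removal of AcOH
Reagents that add atoms: none
Why: α′-Acyloxylation of an enone by a trivalent manganese carboxylate (acetate ligands exchanged for tiglate): the manganese enolate formed at C3 is oxidised with carboxylate transfer to the face anti to the adjacent C4 alkenyl group, which should set the C3 stereocentre trans to C4.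

Step 6
Reactants: 10 (1S,6R)-3-methyl-2-oxo-6-[1-(trifluoromethanesulfonyloxy)ethenyl]cyclohex-3-en-1-yl (2E)-2-methylbut-2-enoate
Product: 11 (1S,2S,6R)-2-hydroxy-3-methyl-6-[1-(trifluoromethanesulfonyloxy)ethenyl]cyclohex-3-en-1-yl (2E)-2-methylbut-2-enoate (hydroxyl cis to the alkenyl group, trans to the ester)
Conditions: NaBH4, CeCl3·7H2O, MeOH, −78 °C; quench with aqueous NH4Cl at −78 °C
Reagents that add atoms: none
Why: Luche reduction (1,2-selective): hydride adds axially to the half-chair in which the C3 and C4 substituents are pseudo-equatorial, giving the pseudo-equatorial C2 alcohol cis to the alkenyl group and trans to the ester, while the low temperature and cold quench should prevent acyl migration.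

Step 7
Reactants: 11 (1S,2S,6R)-2-hydroxy-3-methyl-6-[1-(trifluoromethanesulfonyloxy)ethenyl]cyclohex-3-en-1-yl (2E)-2-methylbut-2-enoate
Product: 12 (1R,2R,3S,4R,6S)-2-hydroxy-1-methyl-4-[1-(trifluoromethanesulfonyloxy)ethenyl]-7-oxabicyclo[4.1.0]heptan-3-yl (2E)-2-methylbut-2-enoate (epoxide cis to the hydroxyl and the alkenyl group)
Conditions: VO(acac)2 (5 mol%), t-BuOOH (in decane), CH2Cl2, 0 °C to rt
Reagents that add atoms: tert-butyl hydroperoxide, CC(C)(C)OO
Why: Hydroxyl-directed epoxidation of an allylic alcohol by the vanadium alkylperoxide delivers oxygen to the alkene face that carries the C2 hydroxyl, so both epoxide stereocentres (C1, C6) are set in one event, cis to the C4 group and trans to the ester; the electron-poor tiglate and enol triflate alkenes should not react.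

Step 8
Reactants: 12 (1R,2R,3S,4R,6S)-2-hydroxy-1-methyl-4-[1-(trifluoromethanesulfonyloxy)ethenyl]-7-oxabicyclo[4.1.0]heptan-3-yl (2E)-2-methylbut-2-enoate
Product: 13 (1S,3S,4R,6S)-1-methyl-2-oxo-4-[1-(trifluoromethanesulfonyloxy)ethenyl]-7-oxabicyclo[4.1.0]heptan-3-yl (2E)-2-methylbut-2-enoate
Conditions: Dess–Martin periodinane, NaHCO3, CH2Cl2, 0 °C to rt
Reagents that add atoms: none
Why: Dess–Martin oxidation of the secondary alcohol under buffered, non-basic conditions should give the epoxy ketone without epimerising the α-acyloxy centre C3 or opening the epoxide.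

Step 9
Reactants: 14 2-methylbut-3-yn-2-ol
Product: 15 (E)-2-methyl-4-(tributylstannyl)but-3-en-2-ol
Conditions: Bu3SnH, PdCl2(PPh3)2 (2 mol%), THF, 0 °C to rt
Reagents that add atoms: tributyltin hydride, CCCC[SnH](CCCC)CCCC
Why: Palladium-catalysed syn hydrostannation of the terminal alkyne places tin at the unhindered terminus, away from the tertiary carbinol, and gives the (E)-alkenylstannane.

Step 10
Reactants: 13 (1S,3S,4R,6S)-1-methyl-2-oxo-4-[1-(trifluoromethanesulfonyloxy)ethenyl]-7-oxabicyclo[4.1.0]heptan-3-yl (2E)-2-methylbut-2-enoate; 15 (E)-2-methyl-4-(tributylstannyl)but-3-en-2-ol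
Product: 16 (1S,3S,4S,6S)-4-[(4E)-6-hydroxy-6-methyl-3-oxohepta-1,4-dien-2-yl]-1-methyl-2-oxo-7-oxabicyclo[4.1.0]heptan-3-yl (2E)-2-methylbut-2-enoate (CNP0263368.1)
Conditions: Pd(PPh3)4 (5 mol%), LiCl, CO (1 atm), THF, 55 °C
Reagents that add atoms: carbon monoxide, [C-]#[O+]
Why: Carbonylative Stille coupling: chloride-assisted oxidative addition of zerovalent palladium into the enol triflate, CO insertion to the acylpalladium, then transmetalation and reductive elimination with retention of the (E)-alkene geometry should give the cross-conjugated dienone under neutral conditions that spare the epoxy ketone, the ester and the tertiary alcohol.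

Compound list
1 | isoprene (2-methylbuta-1,3-diene) | C=CC(C)=C | starting material
2 | methyl vinyl ketone (but-3-en-2-one) | C=CC(C)=O | starting material
3 | (R)-1-(4-methylcyclohex-3-en-1-yl)ethan-1-one | CC(=O)[C@@H]1CCC(C)=CC1 | intermediate
4 | potassium 1-[(1R)-4-methylcyclohex-3-en-1-yl]ethen-1-olate (potassium enolate of 3) | C=C([O-])[C@@H]1CCC(C)=CC1.[K+] | intermediate
5 | 1-[(1R)-4-methylcyclohex-3-en-1-yl]ethenyl trifluoromethanesulfonate | C=C(OS(=O)(=O)C(F)(F)F)[C@@H]1CCC(C)=CC1 | intermediate
6 | (5R)-2-hydroxy-2-methyl-5-[1-(trifluoromethanesulfonyloxy)ethenyl]cyclohexan-1-one, both epimers at C2 | C=C(OS(=O)(=O)C(F)(F)F)[C@@H]1CCC(C)(O)C(=O)C1 | intermediate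
7 | chlorosulfite ester of 6 (tertiary O–S(=O)Cl) | C=C(OS(=O)(=O)C(F)(F)F)[C@@H]1CCC(C)(OS(Cl)=O)C(=O)C1 | intermediate
8 | (5R)-2-methyl-5-[1-(trifluoromethanesulfonyloxy)ethenyl]cyclohex-2-en-1-one | C=C(OS(=O)(=O)C(F)(F)F)[C@@H]1CC=C(C)C(=O)C1 | intermediate
9 | tiglic acid ((E)-2-methylbut-2-enoic acid) | C/C=C(\C)C(=O)O | starting material
10 | (1S,6R)-3-methyl-2-oxo-6-[1-(trifluoromethanesulfonyloxy)ethenyl]cyclohex-3-en-1-yl (2E)-2-methylbut-2-enoate | C=C(OS(=O)(=O)C(F)(F)F)[C@@H]1CC=C(C)C(=O)[C@H]1OC(=O)/C(C)=C/C | intermediate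
11 | (1S,2S,6R)-2-hydroxy-3-methyl-6-[1-(trifluoromethanesulfonyloxy)ethenyl]cyclohex-3-en-1-yl (2E)-2-methylbut-2-enoate | C=C(OS(=O)(=O)C(F)(F)F)[C@@H]1CC=C(C)[C@H](O)[C@H]1OC(=O)/C(C)=C/C | intermediate
12 | (1R,2R,3S,4R,6S)-2-hydroxy-1-methyl-4-[1-(trifluoromethanesulfonyloxy)ethenyl]-7-oxabicyclo[4.1.0]heptan-3-yl (2E)-2-methylbut-2-enoate | C=C(OS(=O)(=O)C(F)(F)F)[C@@H]1C[C@@H]2O[C@]2(C)[C@H](O)[C@H]1OC(=O)/C(C)=C/C | intermediate
13 | (1S,3S,4R,6S)-1-methyl-2-oxo-4-[1-(trifluoromethanesulfonyloxy)ethenyl]-7-oxabicyclo[4.1.0]heptan-3-yl (2E)-2-methylbut-2-enoate | C=C(OS(=O)(=O)C(F)(F)F)[C@@H]1C[C@@H]2O[C@]2(C)C(=O)[C@H]1OC(=O)/C(C)=C/C | intermediate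
14 | 2-methylbut-3-yn-2-ol | CC(C)(O)C#C | starting material
15 | (E)-2-methyl-4-(tributylstannyl)but-3-en-2-ol | CCCC[Sn](CCCC)(CCCC)/C=C/C(C)(C)O | intermediate
16 | (1S,3S,4S,6S)-4-[(4E)-6-hydroxy-6-methyl-3-oxohepta-1,4-dien-2-yl]-1-methyl-2-oxo-7-oxabicyclo[4.1.0]heptan-3-yl (2E)-2-methylbut-2-enoate | C=C(C(=O)/C=C/C(C)(C)O)[C@@H]1C[C@@H]2O[C@]2(C)C(=O)[C@H]1OC(=O)/C(C)=C/C | target

Total step count: 10. Longest linear sequence: 9 steps (steps 1 to 8, then step 10); step 9 is a one-step side branch.

Steps most likely to fail

Step 5. Ligand exchange on manganese may be incomplete, so that acetate transfer competes with tiglate transfer, and the oxygen transfer to the enolate may show poor facial control. Fallback, from 8: kinetic deprotonation at C3 and silylation (LiN(iPr)2, Me3SiCl, THF, −78 °C) should give the cross-conjugated trimethylsilyl dienol ether F1. Rubottom oxidation (mCPBA, NaHCO3, CH2Cl2, −20 °C, then aqueous citric acid) should deliver oxygen anti to the alkenyl group and give the trans hydroxy enone F2. Esterification of F2 with 9 (2,4,6-trichlorobenzoyl chloride, Et3N, then DMAP, toluene) comes back to the route at 10.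

Step 10. Transmetalation of the hindered acylpalladium with the hydroxyl-bearing stannane may be slow, so that CO-free coupling and palladium- or chloride-induced degradation of the α-acyloxy epoxy ketone compete. Fallback, from 13: the same palladium/CO conditions with the small, unfunctionalised tributyl(vinyl)stannane should give the divinyl ketone F3. Cross-metathesis of its monosubstituted vinyl ketone terminus with 2-methylbut-3-en-2-ol (second-generation Hoveyda–Grubbs catalyst, CH2Cl2, 40 °C) should install the (E)-hydroxyalkene and arrive at 16; the 1,1-disubstituted methylene and the tiglate alkene should not take part.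

Step 3. Over-oxidation may occur, either by attack of RuO4 on the enol triflate alkene or by C–C cleavage of the intermediate ruthenate ester. Fallback, from 5: OsO4 (2 mol%) with N-methylmorpholine N-oxide in acetone/H2O should dihydroxylate only the electron-rich ring alkene to the cis-diol F4. Parikh–Doering oxidation of its secondary hydroxyl (SO3·pyridine, DMSO, Et3N, CH2Cl2, 0 °C) leaves the tertiary hydroxyl and comes back to the route at 6.

Further compounds
F1 | step 5 | 1-[(1R)-4-methyl-3-(trimethylsilyloxy)cyclohexa-2,4-dien-1-yl]ethenyl trifluoromethanesulfonate | C=C(OS(=O)(=O)C(F)(F)F)[C@@H]1CC=C(C)C(O[Si](C)(C)C)=C1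
F2 | step 5 | (5R,6S)-6-hydroxy-2-methyl-5-[1-(trifluoromethanesulfonyloxy)ethenyl]cyclohex-2-en-1-one | C=C(OS(=O)(=O)C(F)(F)F)[C@@H]1CC=C(C)C(=O)[C@H]1O
F3 | step 10 | (1S,3S,4S,6S)-1-methyl-2-oxo-4-(3-oxopenta-1,4-dien-2-yl)-7-oxabicyclo[4.1.0]heptan-3-yl (2E)-2-methylbut-2-enoate | C=CC(=O)C(=C)[C@@H]1C[C@@H]2O[C@]2(C)C(=O)[C@H]1OC(=O)/C(C)=C/C
F4 | step 3 | 1-[(1R)-3,4-dihydroxy-4-methylcyclohexyl]ethenyl trifluoromethanesulfonate (cis-diol, both ring faces) | C=C(OS(=O)(=O)C(F)(F)F)[C@@H]1CCC(C)(O)C(O)C1
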